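Numbering (daucane): C1 = quaternary ring-fusion carbon with the angular methyl, C2 and C3 = cyclopentane CH2 groups, C4 = carbinol carbon (OH, isopropyl), C5 = ring-fusion CH, C6 = ester-bearing carbon, C7=C8(CH3), C9, C10.
Endgame: the 4-methoxybenzoate is attached last with inversion at C6 (Mitsunobu), after a formyl group at C3, a traceless activating group, has been excised by oxidation and radical decarboxylation.
Key disconnection: the cyclopentane ring (C1-C2-C3-C4-C5) is cut at C3-C4 and C1-C2, back to a monocyclic cycloheptadienyl isopropyl ketone and acrolein; forward, this is an iron-hydride HAT-initiated radical-polar crossover (3+2) annulation whose ring-closing event is the aldol bond C3-C4.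
Enabling feature: quaternary C1 carries a methyl group and is the vicinal neighbour of C5, which bears the C4 carbinol; C1 is therefore the tertiary radical of a 1-methylidene precursor (CH2 + H = angular methyl), C2-C3 is a two-carbon radical acceptor, and C4 is an isopropyl ketone placed to capture the resulting enolate, with the C5 stereocentre steering C1 and C4.
Ring order: seven-membered ring first (ring-closing metathesis of an acyclic syn-aldol adduct built from 2,5-dimethylhexa-1,5-diene, an isobutyric Weinreb amide and acrolein), five-membered ring second (key step).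

Key step: step 5

Remark (assumption): the sense of induction of (−)-Ipc2BOTf [from (+)-α-pinene] in step 2 is taken from the Paterson enolate model; if the aldol follows the opposite sense, the antipodal reagent is used and nothing else changes.

Step 1
Reactants: 1 2,5-dimethylhexa-1,5-diene; 2 N-methoxy-N,2-dimethylpropanamide
Product: 4 2,8-dimethyl-5-methylidenenon-8-en-3-one, via allyllithium 3 (not isolated)
Conditions: n-BuLi, TMEDA, hexane, 0 °C → rt (1 in excess); then 2, THF, −78 °C; AcOH quench at −78 °C
Reagents that add atoms: none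
Why: Allylic lithiation of the 2-methyl-1-alkene at its methyl group gives a 2-substituted allyllithium with two equivalent termini, and the Weinreb ketone synthesis stops at the β,γ-unsaturated ketone because the chelated tetrahedral adduct survives until the cold acidic quench; no stereocentre is formed.

Step 2
Reactants: 4 2,8-dimethyl-5-methylidenenon-8-en-3-one; 5 acrolein (prop-2-enal)
Product: 7 (4S,5R)-5-hydroxy-2-methyl-4-(5-methylhexa-1,5-dien-2-yl)hept-6-en-3-one, via Z-enol borinate 6 (not isolated)
Conditions: (−)-Ipc2BOTf, i-Pr2NEt, CH2Cl2, −78 °C; then 5, −78 → −20 °C; H2O2, MeOH, pH 7 buffer, 0 °C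
Reagents that add atoms: none
Why: Paterson boron aldol reaction, in which enolisation on the methylene side gives the Z-enol diisopinocampheylborinate that adds through its α-carbon in a chair Zimmerman–Traxler transition state, so the syn relationship of C5 and C6 comes from the Z-enolate geometry and the absolute sense from the isopinocampheyl ligands.

Step 3
Reactants: 7 (4S,5R)-5-hydroxy-2-methyl-4-(5-methylhexa-1,5-dien-2-yl)hept-6-en-3-one
Product: 8 (4S,5R)-5-[(tert-butyldimethylsilyl)oxy]-2-methyl-4-(5-methylhexa-1,5-dien-2-yl)hept-6-en-3-one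
Conditions: TBSOTf, 2,6-lutidine, CH2Cl2, −78 °C
Reagents that add atoms: tert-butyldimethylsilyl trifluoromethanesulfonate, CC(C)(C)[Si](C)(C)OS(=O)(=O)C(F)(F)F
Why: Silyl ether formation with the silyl triflate and a hindered pyridine base at low temperature should outpace enolisation of the doubly activated C5–H and blocks retro-aldol cleavage and later lactol formation; no stereocentre changes.

Step 4
Reactants: 8 (4S,5R)-5-[(tert-butyldimethylsilyl)oxy]-2-methyl-4-(5-methylhexa-1,5-dien-2-yl)hept-6-en-3-one
Product: 9 1-[(1S,2R)-2-[(tert-butyldimethylsilyl)oxy]-4-methyl-7-methylidenecyclohept-3-en-1-yl]-2-methylpropan-1-one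
Conditions: RuCl2(=CHPh)(PCy3)(H2IMes) (second-generation Grubbs catalyst, 5 mol %), CH2Cl2, 40 °C
Reagents that add atoms: none
Why: Ring-closing metathesis can only join the vinyl group and the distal 2-propenyl unit (any ring through the C1 methylidene would be four-membered), which gives the trisubstituted cycloheptene under neutral conditions that leave the epimerisable C5 untouched.

Step 5
Reactants: 9 1-[(1S,2R)-2-[(tert-butyldimethylsilyl)oxy]-4-methyl-7-methylidenecyclohept-3-en-1-yl]-2-methylpropan-1-one; 5 acrolein (prop-2-enal)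
Product: 12 (2S,3R,3aS,4R,8aS)-4-[(tert-butyldimethylsilyl)oxy]-3-hydroxy-6,8a-dimethyl-3-(propan-2-yl)-1,2,3,3a,4,7,8,8a-octahydroazulene-2-carbaldehyde, via C1 tertiary radical 10 (not isolated), via iron enolate 11 (not isolated)
Conditions: Fe(acac)3 (30 mol %), PhSiH3, 5 (3 equiv, slow addition), EtOH–(CH2OH)2 (4:1), 0 °C → rt
Reagents that add atoms: none
Why: An iron hydride formed from Fe(acac)3 and PhSiH3 transfers a hydrogen atom to the CH2 terminus of the exocyclic 1,1-disubstituted alkene, which creates the C1 methyl group and the tertiary C1 radical 10; Giese addition to acrolein forms C1–C2, divalent iron reduces the α-formyl radical to the trivalent iron enolate 11, and this enolate closes the cyclopentane by intramolecular aldol addition of C3 to the C4 ketone. The closest known reaction type is the HAT-initiated radical-polar crossover annulation of alkenyl ketones with enals (reductive olefin coupling followed by aldol capture of the enolate). The five-membered ring closes in the 5-(enolexo)-exo-trig mode. C1 is set because acrolein approaches the planar radical anti to the vicinal isobutyryl group on C5 and to the C6 silyloxy group (both β), which places C2 α and the methyl β and so fixes the trans ring fusion; C4 is set because the ketone reacts through the rotamer with the isopropyl group over H5 and the oxygen toward C6 in an iron-bridged transition state, which gives the β-hydroxyl, and the same chelate places the C3 formyl group cis to that hydroxyl (this centre is removed later). The step needs hydrogen atom transfer to the exocyclic alkene rather than to the trisubstituted C7=C8 bond, which the higher reactivity of 1,1-disubstituted alkenes and the flanking silyloxy group should secure, and radical capture faster than reduction, which the excess of acrolein should secure.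

Step 6
Reactants: 12 (2S,3R,3aS,4R,8aS)-4-[(tert-butyldimethylsilyl)oxy]-3-hydroxy-6,8a-dimethyl-3-(propan-2-yl)-1,2,3,3a,4,7,8,8a-octahydroazulene-2-carbaldehyde
Product: 13 (2S,3R,3aS,4R,8aS)-4-[(tert-butyldimethylsilyl)oxy]-3-hydroxy-6,8a-dimethyl-3-(propan-2-yl)-1,2,3,3a,4,7,8,8a-octahydroazulene-2-carboxylic acid
Conditions: NaClO2, NaH2PO4, 2-methylbut-2-ene, t-BuOH/H2O, 0 °C → rt
Reagents that add atoms: sodium chlorite, [Na+].[O-]Cl=O
Why: Pinnick oxidation converts the aldehyde to the acid under buffered conditions with 2-methylbut-2-ene as hypochlorite scavenger, which should protect the ring alkene and avoid retro-aldol cleavage; the C3 configuration is kept but is irrelevant.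

Step 7
Reactants: 13 (2S,3R,3aS,4R,8aS)-4-[(tert-butyldimethylsilyl)oxy]-3-hydroxy-6,8a-dimethyl-3-(propan-2-yl)-1,2,3,3a,4,7,8,8a-octahydroazulene-2-carboxylic acid
Product: 15 (3R,3aS,4R,8aS)-4-[(tert-butyldimethylsilyl)oxy]-6,8a-dimethyl-3-(propan-2-yl)-1,2,3,3a,4,7,8,8a-octahydroazulen-3-ol, via Barton ester 14 (not isolated)
Conditions: 1-hydroxypyridine-2(1H)-thione, DCC, DMAP (cat.), CH2Cl2, 0 °C → rt, dark; then t-BuSH, hν (tungsten lamp), rt
Reagents that add atoms: none
Why: Barton reductive decarboxylation, in which the thiohydroxamate ester fragments under visible light to the secondary C3 radical that takes a hydrogen atom from the thiol and so erases the temporary C3 stereocentre, while a β-hydroxy radical does not fragment and the tertiary alcohol is kept.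

Step 8
Reactants: 15 (3R,3aS,4R,8aS)-4-[(tert-butyldimethylsilyl)oxy]-6,8a-dimethyl-3-(propan-2-yl)-1,2,3,3a,4,7,8,8a-octahydroazulen-3-ol
Product: 16 (3R,3aS,4R,8aS)-6,8a-dimethyl-3-(propan-2-yl)-1,2,3,3a,4,7,8,8a-octahydroazulene-3,4-diol
Conditions: Bu4NF, THF, rt → 40 °C
Reagents that add atoms: none
Why: Fluoride-mediated desilylation frees the allylic C6 alcohol without touching the tertiary alcohol or the alkene; no stereocentre changes.

Step 9
Reactants: 16 (3R,3aS,4R,8aS)-6,8a-dimethyl-3-(propan-2-yl)-1,2,3,3a,4,7,8,8a-octahydroazulene-3,4-diol; 17 4-methoxybenzoic acid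
Product: 18 (3R,3aS,4S,8aS)-3-hydroxy-6,8a-dimethyl-3-(propan-2-yl)-1,2,3,3a,4,7,8,8a-octahydroazulen-4-yl 4-methoxybenzoate
Conditions: PPh3, DIAD, toluene, 0 °C → rt
Reagents that add atoms: none
Why: Mitsunobu esterification, in which only the secondary allylic alcohol is activated (the tertiary C4 alcohol is inert) and the carboxylate displaces it by SN2 from the α face, so C6 is inverted to the required configuration, while the cis C4 hydroxyl cannot reach the backside and oxetane formation is excluded.

Compound list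
1 | 2,5-dimethylhexa-1,5-diene | C=C(C)CCC(C)=C | starting material
2 | N-methoxy-N,2-dimethylpropanamide | CC(C)C(=O)N(C)OC | starting material
3 | (5-methyl-2-methylidenehex-5-en-1-yl)lithium | [Li]CC(=C)CCC(C)=C | intermediate
4 | 2,8-dimethyl-5-methylidenenon-8-en-3-one | CC(C)C(=O)CC(=C)CCC(C)=C | intermediate
5 | acrolein (prop-2-enal) | C=CC=O | starting material
6 | (Z)-enol diisopinocampheylborinate of 4, boron on the enol oxygen, O and the C5 substituent cis | C[C@H]1[C@H](B(O/C(C(C)C)=C\C(=C)CCC(C)=C)[C@@H]3C[C@@H]4C[C@H]([C@H]3C)C4(C)C)C[C@@H]2C[C@H]1C2(C)C | intermediate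
7 | (4S,5R)-5-hydroxy-2-methyl-4-(5-methylhexa-1,5-dien-2-yl)hept-6-en-3-one | CC(C)C(=O)[C@@H](C(=C)CCC(C)=C)[C@H](O)C=C | intermediate
8 | (4S,5R)-5-[(tert-butyldimethylsilyl)oxy]-2-methyl-4-(5-methylhexa-1,5-dien-2-yl)hept-6-en-3-one | CC(C)C(=O)[C@@H](C(=C)CCC(C)=C)[C@H](O[Si](C)(C)C(C)(C)C)C=C | intermediate
9 | 1-[(1S,2R)-2-[(tert-butyldimethylsilyl)oxy]-4-methyl-7-methylidenecyclohept-3-en-1-yl]-2-methylpropan-1-one | CC(C)(C)[Si](C)(C)O[C@@H]1C=C(C)CCC(=C)[C@@H]1C(=O)C(C)C | intermediate
10 | tertiary C1 radical of 9 after hydrogen atom addition to the methylidene carbon | CC(C)(C)[Si](C)(C)O[C@@H]1C=C(C)CC[C](C)[C@@H]1C(=O)C(C)C | intermediate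
11 | iron-bound aldehyde enolate of the Giese adduct, drawn as the free enolate | CC(C)(C)[Si](C)(C)O[C@@H]1C=C(C)CC[C@@](C)(CC=C[O-])[C@@H]1C(=O)C(C)C | intermediate
12 | (2S,3R,3aS,4R,8aS)-4-[(tert-butyldimethylsilyl)oxy]-3-hydroxy-6,8a-dimethyl-3-(propan-2-yl)-1,2,3,3a,4,7,8,8a-octahydroazulene-2-carbaldehyde | CC(C)(C)[Si](C)(C)O[C@@H]2C=C(C)CC[C@@]3(C)C[C@H](C=O)[C@@](O)(C(C)C)[C@H]23 | intermediate
13 | (2S,3R,3aS,4R,8aS)-4-[(tert-butyldimethylsilyl)oxy]-3-hydroxy-6,8a-dimethyl-3-(propan-2-yl)-1,2,3,3a,4,7,8,8a-octahydroazulene-2-carboxylic acid | CC(C)(C)[Si](C)(C)O[C@@H]2C=C(C)CC[C@@]3(C)C[C@H](C(=O)O)[C@@](O)(C(C)C)[C@H]23 | intermediate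
14 | 2-thioxopyridin-1(2H)-yl ester of 13 (Barton ester) | CC(C)(C)[Si](C)(C)O[C@@H]2C=C(C)CC[C@@]3(C)C[C@H](C(=O)ON4C=CC=CC4=S)[C@@](O)(C(C)C)[C@H]23 | intermediate
15 | (3R,3aS,4R,8aS)-4-[(tert-butyldimethylsilyl)oxy]-6,8a-dimethyl-3-(propan-2-yl)-1,2,3,3a,4,7,8,8a-octahydroazulen-3-ol | CC(C)(C)[Si](C)(C)O[C@@H]2C=C(C)CC[C@@]3(C)CC[C@@](O)(C(C)C)[C@H]23 | intermediate
16 | (3R,3aS,4R,8aS)-6,8a-dimethyl-3-(propan-2-yl)-1,2,3,3a,4,7,8,8a-octahydroazulene-3,4-diol | O[C@@H]2C=C(C)CC[C@@]3(C)CC[C@@](O)(C(C)C)[C@H]23 | intermediate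
17 | 4-methoxybenzoic acid | COc1ccc(C(=O)O)cc1 | starting material
18 | (3R,3aS,4S,8aS)-3-hydroxy-6,8a-dimethyl-3-(propan-2-yl)-1,2,3,3a,4,7,8,8a-octahydroazulen-4-yl 4-methoxybenzoate | COc1ccc(C(=O)O[C@H]2C=C(C)CC[C@@]3(C)CC[C@@](O)(C(C)C)[C@H]23)cc1 | target

Total step count: 9. Longest linear sequence: 9 steps (from 1).

Steps most likely to fail

Step 5. The iron enolate may be protonated before the aldol closure, the C1 radical may be hydrogenated instead of captured, reversible hydrogen atom transfer may move the exocyclic alkene into the ring, or acrolein may add from the wrong face. The fallback separates the radical and the polar event and closes the ring by enamine catalysis. It sets out from 9: the Fe(acac)3/PhSiH3 reductive olefin coupling with acrolein is run in ethanol to give the open keto-aldehyde 3-[(1S,2S,3R)-3-[(tert-butyldimethylsilyl)oxy]-1,5-dimethyl-2-(2-methylpropanoyl)cyclohept-4-en-1-yl]propanal F1. A secondary-amine-catalysed intramolecular aldol addition (L-proline or pyrrolidine/AcOH, 5-enolexo attack of the aldehyde enamine on the ketone) then forms C3–C4 and comes back to the route at 12.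

Step 2. The boron aldol may give insufficient enantio- or diastereoselectivity, the dienolate may react at its γ-carbon, or the exocyclic alkene may migrate into conjugation. The fallback replaces reagent control by auxiliary control and sets out from 1. Lithiation as in step 1 with a CO2 quench gives 6-methyl-3-methylidenehept-6-enoic acid F2. Mixed-anhydride acylation (PivCl, Et3N; lithiated (S)-4-benzyl-1,3-oxazolidin-2-one) gives (4S)-4-benzyl-3-(6-methyl-3-methylidenehept-6-enoyl)-1,3-oxazolidin-2-one F3. An Evans syn-aldol reaction (Bu2BOTf, Et3N, then 5) gives (4S)-4-benzyl-3-[(2S,3R)-3-hydroxy-2-(5-methylhexa-1,5-dien-2-yl)pent-4-enoyl]-1,3-oxazolidin-2-one F4. Transamidation (Me3Al, MeNHOMe·HCl) gives (2S,3R)-3-hydroxy-N-methoxy-N-methyl-2-(5-methylhexa-1,5-dien-2-yl)pent-4-enamide F5, and silylation (TBSOTf, 2,6-lutidine) gives (2S,3R)-3-[(tert-butyldimethylsilyl)oxy]-N-methoxy-N-methyl-2-(5-methylhexa-1,5-dien-2-yl)pent-4-enamide F6. Addition of i-PrMgCl (or i-PrLi) comes back to the route at 8.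

Step 9. The activated allylic alcohol may eliminate to the diene, substitution may occur with allylic transposition, or the crowded α face may prevent inversion. The fallback inverts C6 by a redox pair and then acylates with retention; it sets out from 16. MnO2 oxidation of the allylic alcohol gives (3R,3aR,8aS)-3-hydroxy-6,8a-dimethyl-3-(propan-2-yl)-2,3,3a,7,8,8a-hexahydroazulen-4(1H)-one F7. Hydroxyl-directed reduction with Me4NBH(OAc)3 (AcOH/MeCN, −20 °C) should deliver hydride from the C4 hydroxyl to the β face and give the 1,3-anti diol (3R,3aS,4S,8aS)-6,8a-dimethyl-3-(propan-2-yl)-1,2,3,3a,4,7,8,8a-octahydroazulene-3,4-diol F8. Acylation of the secondary alcohol with 4-methoxybenzoyl chloride (pyridine, DMAP) comes back to the route at 18.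

Further compounds
F1 | step 5 | 3-[(1S,2S,3R)-3-[(tert-butyldimethylsilyl)oxy]-1,5-dimethyl-2-(2-methylpropanoyl)cyclohept-4-en-1-yl]propanal | CC(C)(C)[Si](C)(C)O[C@@H]2C=C(C)CC[C@@](C)(CCC=O)[C@@H]2C(=O)C(C)C
F2 | step 2 | 6-methyl-3-methylidenehept-6-enoic acid | OC(=O)CC(=C)CCC(C)=C
F3 | step 2 | (4S)-4-benzyl-3-(6-methyl-3-methylidenehept-6-enoyl)-1,3-oxazolidin-2-one | O=C1OC[C@H](Cc2ccccc2)N1C(=O)CC(=C)CCC(C)=C
F4 | step 2 | (4S)-4-benzyl-3-[(2S,3R)-3-hydroxy-2-(5-methylhexa-1,5-dien-2-yl)pent-4-enoyl]-1,3-oxazolidin-2-one | O=C1OC[C@H](Cc2ccccc2)N1C(=O)[C@@H](C(=C)CCC(C)=C)[C@H](O)C=C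
F5 | step 2 | (2S,3R)-3-hydroxy-N-methoxy-N-methyl-2-(5-methylhexa-1,5-dien-2-yl)pent-4-enamide | CON(C)C(=O)[C@@H](C(=C)CCC(C)=C)[C@H](O)C=C
F6 | step 2 | (2S,3R)-3-[(tert-butyldimethylsilyl)oxy]-N-methoxy-N-methyl-2-(5-methylhexa-1,5-dien-2-yl)pent-4-enamide | CON(C)C(=O)[C@@H](C(=C)CCC(C)=C)[C@H](O[Si](C)(C)C(C)(C)C)C=C
F7 | step 9 | (3R,3aR,8aS)-3-hydroxy-6,8a-dimethyl-3-(propan-2-yl)-2,3,3a,7,8,8a-hexahydroazulen-4(1H)-one | O=C2C=C(C)CC[C@@]3(C)CC[C@@](O)(C(C)C)[C@H]23
F8 | step 9 | (3R,3aS,4S,8aS)-6,8a-dimethyl-3-(propan-2-yl)-1,2,3,3a,4,7,8,8a-octahydroazulene-3,4-diol | O[C@H]2C=C(C)CC[C@@]3(C)CC[C@@](O)(C(C)C)[C@H]23
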